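**Retrosynthetic overview**
1. Target 27 ← bis-angeloylation of triol 22 ← hydroxyl-directed relay reduction of triketone 21 (sets C1, C3) ← conjugate methylation of tricyclic enone 18 (sets C10).
2. Key disconnection: both bridges are closed onto a preformed cyclobutene in one operation – ring A by an intramolecular Michael addition (C6–C11) and ring B by an aldol condensation (C9=C10), 15 → 17.
3. Monocyclic 15 ← dianion aldol of methyl 2-methylacetoacetate with keto-dialdehyde 11.
4. 11 ← auxiliary-controlled [2+2] of dimenthyl fumarate with ketene dimethyl acetal, then C-methylation, enol triflate/Stille acetylation and redox adjustment.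
5. Ring order: cyclobutane first, then the seven-membered ring A and the six-membered ring B together.

Atom labels used in names: C4 (methyl-bearing), C5, C6, C7 = cyclobutane; bridge A = C3–C2–C1–C11 from C4 to C6 (C11 carries CH3 and C12); bridge B = C8–C9–C10 from C7 to C5. In these labels the target is 1R,3R,4R,5S,6S,7R,10R,11S.

Assumption: di-(+)-menthyl fumarate is taken to give the (1R,2S) cycloadduct 3 (mirror image of the adduct from the (−)-menthyl ester); if the facial sense is the opposite, the (−)-menthyl ester is used and nothing else changes.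

**Step 1**
Reactants: 1 di-(+)-menthyl fumarate; 2 1,1-dimethoxyethene
Product: 3 bis[(1S,2R,5S)-menthyl] (1R,2S)-3,3-dimethoxycyclobutane-1,2-dicarboxylate
Conditions: Et2AlCl (2 equiv), toluene, −78 °C
Reagents that add atoms: none
Why: Lewis acid-promoted stepwise [2+2] cycloaddition (Michael addition of the ketene acetal carbon, then closure of the aluminium enolate onto the oxocarbenium carbon), in which the two menthyl esters block one face of the (E)-alkene so that C4 and C5 form as one trans pair (4S,5R).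

**Step 2**
Reactants: 3
Product: 4 bis[(1S,2R,5S)-menthyl] (1R,2S)-3-oxocyclobutane-1,2-dicarboxylate
Conditions: TsOH·H2O (0.1 equiv), acetone/H2O 10:1, 23 °C
Reagents that add atoms: water O
Why: Acid-catalysed acetal hydrolysis; C5 is untouched and C4, now the α-carbon of a β-keto ester, is reset in step 3.

**Step 3**
Reactants: 4
Product: 5 bis[(1S,2R,5S)-menthyl] (1R,2R)-2-methyl-3-oxocyclobutane-1,2-dicarboxylate
Conditions: MeI (3 equiv), K2CO3 (2 equiv), acetone, 23 °C
Reagents that add atoms: iodomethane CI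
Why: C-Alkylation of the β-keto ester enolate, in which iodomethane approaches planar C4 anti to the C5 ester so that the quaternary centre forms as 4R with the methyl group trans to that ester.

**Step 4**
Reactants: 5
Product: 7 bis[(1S,2R,5S)-menthyl] (1R,2R)-2-methyl-3-(trifluoromethylsulfonyloxy)cyclobut-3-ene-1,2-dicarboxylate, via potassium enolate 6 (not isolated)
Conditions: KN(SiMe3)2 (1.1 equiv), THF, −78 °C; PhNTf2 (1.2 equiv), −78 to 0 °C
Reagents that add atoms: N-phenylbis(trifluoromethanesulfonimide) O=S(=O)(N(c1ccccc1)S(=O)(=O)C(F)(F)F)C(F)(F)F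
Why: Kinetic enolate formation and O-sulfonylation; C4 is quaternary, so only C6 can enolise and the enol triflate is regiodefined, with no stereocentre touched.

**Step 5**
Reactants: 7
Product: 9 bis[(1S,2R,5S)-menthyl] (1R,2R)-3-acetyl-2-methylcyclobut-3-ene-1,2-dicarboxylate, via ethoxyvinyl diene 8 (not isolated)
Conditions: tributyl(1-ethoxyvinyl)stannane (1.3 equiv), Pd(PPh3)4 (5 mol%), LiCl (3 equiv), THF, 65 °C; then 1 M HCl, 23 °C
Reagents that add atoms: tributyl(1-ethoxyvinyl)stannane CCOC(=C)[Sn](CCCC)(CCCC)CCCC; water O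
Why: Stille cross-coupling of the enol triflate with the acyl-anion equivalent, then enol ether hydrolysis, installs the acetyl group on C7 without touching C4 or C5.

**Step 6**
Reactants: 9
Product: 10 [(1R,2R)-3-(1-hydroxyethyl)-2-methylcyclobut-3-ene-1,2-diyl]dimethanol
Conditions: iBu2AlH (7 equiv), CH2Cl2, −78 to 0 °C; aqueous KNaC4H4O6
Reagents that add atoms: none
Why: Hydride reduction of both esters (the auxiliary is released as menthol) and 1,2-reduction of the enone; the new carbinol carbon C8 forms as a mixture that is removed in step 7.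

**Step 7**
Reactants: 10
Product: 11 (1S,2R)-3-acetyl-2-methylcyclobut-3-ene-1,2-dicarbaldehyde
Conditions: (COCl)2 (4 equiv), DMSO (8 equiv), CH2Cl2, −78 °C; Et3N (12 equiv), −78 to 0 °C; used crude
Reagents that add atoms: none
Why: Swern oxidation of all three carbinols; C5 becomes α to a formyl group and vinylogously α to the enone, so it equilibrates (trans-dialdehyde favoured), which is harmless because it is fixed only in step 9.

**Step 8**
Reactants: 11; 12 methyl 2-methyl-3-oxobutanoate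
Product: 15 methyl 5-[(1R)-2-acetyl-4-formyl-1-methylcyclobut-2-en-1-yl]-5-hydroxy-2-methyl-3-oxopentanoate, via lithium dienolate 13 (not isolated), via ketoester dianion 14 (not isolated)
Conditions: 12 (1.3 equiv), LiN(iPr)2 (2.7 equiv), THF, −78 to 0 °C; separately 11, LiN(SiMe3)2 (1.05 equiv), THF, −78 °C; combine at −78 °C, 1 h; AcOH quench
Reagents that add atoms: none
Why: Dianion aldol addition of the γ-carbon of the β-keto ester to the only remaining electrophile, the non-enolisable C3 formyl group, while the formyl/acetyl-cyclobutene unit is protected in situ as its vinylogous enolate 13; C3 forms as an epimer mixture that is erased in step 10 and C11 stays epimerisable.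

**Step 9 (key step)**
Reactants: 15
Product: 17 methyl (1S,2S,3R,7R,8R)-6-hydroxy-3,7-dimethyl-4,9-dioxotricyclo[5.4.0.0^{2,8}]undec-10-ene-3-carboxylate, via Michael adduct 16 (not isolated)
Conditions: FeCl3·6H2O (10 mol%), CH2Cl2, 23 °C; then pyrrolidine (0.3 equiv), AcOH (0.3 equiv), 40 °C, same flask
Reagents that add atoms: none
Why: Proposed new method: the iron-bound β-keto ester enolate, held on the upper face by the C3 tether, adds to C6 of the acetylcyclobutene (intramolecular Michael addition; closest precedents are FeCl3-catalysed Michael additions of β-keto esters to enones and Robinson-type annulations) to close ring A, and only once the cyclobutene is saturated can the acetyl enamine condense with the C10 formyl group (intramolecular aldol condensation) to close ring B; C6 is set by the tether (bond cis to C3), C5 and C7 epimerise through their enols until both carbonyl arms are cis (the only geometry that closes ring B), and C11 is set by the metal bridging the ester and the s-cis enone oxygen so that CO2Me lies on the C7 side.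

**Step 10**
Reactants: 17
Product: 18 methyl (1S,2S,3R,7R,8R)-3,7-dimethyl-4,6,9-trioxotricyclo[5.4.0.0^{2,8}]undec-10-ene-3-carboxylate
Conditions: Dess–Martin periodinane (1.5 equiv), NaHCO3, CH2Cl2, 23 °C
Reagents that add atoms: none
Why: Dess–Martin oxidation of the secondary alcohol converts both C3 epimers into one ring A 1,3-diketone; no other stereocentre can enolise (C11 is quaternary, C5 and C7 are bridgeheads).

**Step 11**
Reactants: 18
Product: 21 (1S,2S,3S,7R,8R,11R)-3-(hydroxymethyl)-3,7,11-trimethyltricyclo[5.4.0.0^{2,8}]undecane-4,6,9-trione, via lithium diketonate 19 (not isolated), via lithium bis-enolate 20 (not isolated)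
Conditions: LiN(SiMe3)2 (1.1 equiv), THF, −78 °C; Me2CuLi (2 equiv), −78 to −30 °C; then LiAlH4 (3 equiv), −78 to 0 °C; aqueous KNaC4H4O6
Reagents that add atoms: Me2CuLi [Li+].C[Cu-]C
Why: With ring A masked as its diketonate, Gilman conjugate addition to the ring B enone from the face remote from the C4 methyl group sets C10 (R) and leaves C8 as its enolate, so that LiAlH4 (enolate protection) reduces only the ester to the C12 carbinol.

**Step 12**
Reactants: 21
Product: 22 (1S,2S,3S,4R,6R,7R,8R,11R)-4,6-dihydroxy-3-(hydroxymethyl)-3,7,11-trimethyltricyclo[5.4.0.0^{2,8}]undecan-9-one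
Conditions: Me4NBH(OAc)3 (6 equiv), MeCN/AcOH 1:1, −20 to 23 °C
Reagents that add atoms: none
Why: Evans–Saksena hydroxyl-directed reduction used as a relay: the C12 alkoxyborohydride delivers hydride to C1 on the face it occupies (C1 R, hydroxyl cis to the C11 methyl), the new C1 alkoxyborohydride then delivers to C3 from the opposite face (anti-1,3-diol, C3 R), and the undirected C8 ketone is left.

**Step 13**
Reactants: 22
Product: 23 (1S,2S,3S,4R,6R,7R,8R,11R)-3-{[tert-butyl(dimethyl)silyl]oxymethyl}-4,6-dihydroxy-3,7,11-trimethyltricyclo[5.4.0.0^{2,8}]undecan-9-one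
Conditions: t-BuMe2SiCl (1.1 equiv), imidazole, DMF, 0 °C
Reagents that add atoms: tert-butyl(chloro)dimethylsilane CC(C)(C)[Si](C)(C)Cl
Why: Silylation is selective for the primary hydroxyl group over the two secondary hydroxyl groups flanked by quaternary carbons.

**Step 14**
Reactants: 23; 24 angelic acid
Product: 26 (1S,2S,3S,4R,6R,7R,8R,11R)-3-{[tert-butyl(dimethyl)silyl]oxymethyl}-3,7,11-trimethyl-9-oxotricyclo[5.4.0.0^{2,8}]undecane-4,6-diyl bis[(2Z)-2-methylbut-2-enoate], via mixed anhydride 25 (not isolated)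
Conditions: 24 (6 equiv), 2,4,6-trichlorobenzoyl chloride (6 equiv), Et3N (7 equiv), toluene, 23 °C, 2 h; then 23, 80 °C, 24 h
Reagents that add atoms: none
Why: Yamaguchi-type esterification through the mixed anhydride without a nucleophilic catalyst acylates both secondary alcohols and keeps the (Z)-geometry of the angelate; no stereocentre changes.

**Step 15**
Reactants: 26
Product: 27 target
Conditions: HF·pyridine, THF, 0 to 23 °C
Reagents that add atoms: none
Why: Fluoride-mediated Si–O cleavage under weakly acidic conditions frees the primary alcohol without acyl migration or angelate-to-tiglate isomerisation.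

**Compound list**
1 | bis[(1S,2R,5S)-2-isopropyl-5-methylcyclohexyl] (E)-but-2-enedioate (di-(+)-menthyl fumarate) | CC(C)[C@H]1CC[C@H](C)C[C@@H]1OC(=O)/C=C/C(=O)O[C@H]1C[C@@H](C)CC[C@@H]1C(C)C | starting material
2 | 1,1-dimethoxyethene | C=C(OC)OC | starting material
3 | bis[(1S,2R,5S)-menthyl] (1R,2S)-3,3-dimethoxycyclobutane-1,2-dicarboxylate (trans; labels 4S,5R) | CC(C)[C@H]1CC[C@H](C)C[C@@H]1OC(=O)[C@H]2[C@H](C(=O)O[C@H]3C[C@@H](C)CC[C@@H]3C(C)C)CC2(OC)OC | intermediate
4 | bis[(1S,2R,5S)-menthyl] (1R,2S)-3-oxocyclobutane-1,2-dicarboxylate | CC(C)[C@H]1CC[C@H](C)C[C@@H]1OC(=O)[C@H]2[C@H](C(=O)O[C@H]3C[C@@H](C)CC[C@@H]3C(C)C)CC2=O | intermediate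
5 | bis[(1S,2R,5S)-menthyl] (1R,2R)-2-methyl-3-oxocyclobutane-1,2-dicarboxylate (esters cis; labels 4R,5R) | CC(C)[C@H]1CC[C@H](C)C[C@@H]1OC(=O)[C@]2(C)[C@H](C(=O)O[C@H]3C[C@@H](C)CC[C@@H]3C(C)C)CC2=O | intermediate
6 | potassium enolate of 5 (not isolated) | CC(C)[C@H]1CC[C@H](C)C[C@@H]1OC(=O)[C@]2(C)[C@H](C(=O)O[C@H]3C[C@@H](C)CC[C@@H]3C(C)C)C=C2[O-].[K+] | intermediate
7 | bis[(1S,2R,5S)-menthyl] (1R,2R)-2-methyl-3-(trifluoromethylsulfonyloxy)cyclobut-3-ene-1,2-dicarboxylate | CC(C)[C@H]1CC[C@H](C)C[C@@H]1OC(=O)[C@]2(C)[C@H](C(=O)O[C@H]3C[C@@H](C)CC[C@@H]3C(C)C)C=C2OS(=O)(=O)C(F)(F)F | intermediate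
8 | bis[(1S,2R,5S)-menthyl] (1R,2R)-3-(1-ethoxyethenyl)-2-methylcyclobut-3-ene-1,2-dicarboxylate (not isolated) | CC(C)[C@H]1CC[C@H](C)C[C@@H]1OC(=O)[C@]2(C)[C@H](C(=O)O[C@H]3C[C@@H](C)CC[C@@H]3C(C)C)C=C2C(=C)OCC | intermediate
9 | bis[(1S,2R,5S)-menthyl] (1R,2R)-3-acetyl-2-methylcyclobut-3-ene-1,2-dicarboxylate | CC(C)[C@H]1CC[C@H](C)C[C@@H]1OC(=O)[C@]2(C)[C@H](C(=O)O[C@H]3C[C@@H](C)CC[C@@H]3C(C)C)C=C2C(C)=O | intermediate
10 | [(1R,2R)-3-(1-hydroxyethyl)-2-methylcyclobut-3-ene-1,2-diyl]dimethanol (both epimers at the hydroxyethyl carbon) | OC[C@]1(C)[C@H](CO)C=C1C(C)O | intermediate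
11 | (1S,2R)-3-acetyl-2-methylcyclobut-3-ene-1,2-dicarbaldehyde (trans-dialdehyde drawn; ring C1 = label C5 epimerises freely; labels 4R) | O=C[C@]1(C)[C@@H](C=O)C=C1C(C)=O | intermediate
12 | methyl 2-methyl-3-oxobutanoate (racemic) | COC(=O)C(C)C(C)=O | starting material
13 | lithium dienolate of 11, deprotonated at C5 (not isolated) | [Li+].[O-]C=C1C=C(C(C)=O)[C@]1(C)C=O | intermediate
14 | dilithium dianion of 12 (not isolated) | [Li+].[Li+].C=C([O-])C(C)=C([O-])OC | intermediate
15 | methyl 5-[(1R)-2-acetyl-4-formyl-1-methylcyclobut-2-en-1-yl]-5-hydroxy-2-methyl-3-oxopentanoate (epimers at C3, C11, C5; in equilibrium with the C3–O/C10 lactol) | COC(=O)C(C)C(=O)CC(O)[C@]1(C)C(C=O)C=C1C(C)=O | intermediate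
16 | methyl 7-acetyl-8-formyl-5-hydroxy-2,6-dimethyl-3-oxobicyclo[4.1.1]octane-2-carboxylate (labels 4R,5S,6S,7R,11R; C3 epimers; not isolated) | O=C1CC(O)[C@]2(C)[C@@H](C=O)[C@@H]([C@H]2C(C)=O)[C@@]1(C)C(=O)OC | intermediate
17 | methyl (1S,2S,3R,7R,8R)-6-hydroxy-3,7-dimethyl-4,9-dioxotricyclo[5.4.0.0^{2,8}]undec-10-ene-3-carboxylate (labels 4R,5S,6S,7R,11R; C3 epimers) | O=C1CC(O)[C@]2(C)[C@@H]3[C@@H]([C@H]2C(=O)C=C3)[C@@]1(C)C(=O)OC | intermediate
18 | methyl (1S,2S,3R,7R,8R)-3,7-dimethyl-4,6,9-trioxotricyclo[5.4.0.0^{2,8}]undec-10-ene-3-carboxylate | O=C1CC(=O)[C@]2(C)[C@@H]3[C@@H]([C@H]2C(=O)C=C3)[C@@]1(C)C(=O)OC | intermediate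
19 | lithium diketonate of 18 (ring A; not isolated) | [Li+].[O-]C1=CC(=O)[C@]2(C)[C@@H]3[C@@H]([C@H]2C(=O)C=C3)[C@@]1(C)C(=O)OC | intermediate
20 | dilithium bis-enolate after conjugate methylation (ring A diketonate, C8 enolate; not isolated) | [Li+].[Li+].[O-]C1=CC(=O)[C@]2(C)[C@@H]3[C@@H]([C@H]2C([O-])=C[C@H]3C)[C@@]1(C)C(=O)OC | intermediate
21 | (1S,2S,3S,7R,8R,11R)-3-(hydroxymethyl)-3,7,11-trimethyltricyclo[5.4.0.0^{2,8}]undecane-4,6,9-trione | O=C1CC(=O)[C@]2(C)[C@@H]3[C@@H]([C@H]2C(=O)C[C@H]3C)[C@@]1(C)CO | intermediate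
22 | (1S,2S,3S,4R,6R,7R,8R,11R)-4,6-dihydroxy-3-(hydroxymethyl)-3,7,11-trimethyltricyclo[5.4.0.0^{2,8}]undecan-9-one | O[C@@H]1C[C@@H](O)[C@]2(C)[C@@H]3[C@@H]([C@H]2C(=O)C[C@H]3C)[C@@]1(C)CO | intermediate
23 | 3-{[tert-butyl(dimethyl)silyl]oxymethyl} ether of 22 | O[C@@H]1C[C@@H](O)[C@]2(C)[C@@H]3[C@@H]([C@H]2C(=O)C[C@H]3C)[C@@]1(C)CO[Si](C)(C)C(C)(C)C | intermediate
24 | (2Z)-2-methylbut-2-enoic acid (angelic acid) | C/C=C(/C)C(=O)O | starting material
25 | (2Z)-2-methylbut-2-enoic 2,4,6-trichlorobenzoic anhydride (not isolated) | C/C=C(/C)C(=O)OC(=O)c1c(Cl)cc(Cl)cc1Cl | intermediate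
26 | (1S,2S,3S,4R,6R,7R,8R,11R)-3-{[tert-butyl(dimethyl)silyl]oxymethyl}-3,7,11-trimethyl-9-oxotricyclo[5.4.0.0^{2,8}]undecane-4,6-diyl bis[(2Z)-2-methylbut-2-enoate] | C/C=C(/C)C(=O)O[C@@H]1C[C@@H](OC(=O)/C(C)=C\C)[C@]2(C)[C@@H]3[C@@H]([C@H]2C(=O)C[C@H]3C)[C@@]1(C)CO[Si](C)(C)C(C)(C)C | intermediate
27 | (1S,2S,3S,4R,6R,7R,8R,11R)-3-(hydroxymethyl)-3,7,11-trimethyl-9-oxotricyclo[5.4.0.0^{2,8}]undecane-4,6-diyl bis[(2Z)-2-methylbut-2-enoate] | C/C=C(/C)C(=O)O[C@@H]1C[C@@H](OC(=O)/C(C)=C\C)[C@]2(C)[C@@H]3[C@@H]([C@H]2C(=O)C[C@H]3C)[C@@]1(C)CO | target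

**Step count**
Total steps: 15. Longest linear sequence: 15 steps (1 → 27).

**Steps most likely to fail**

Step 9 (double annulation). The seven-membered Michael closure may lose to aldol chemistry of the free formyl and acetyl groups, and the C11 configuration rests on the chelate model. The fallback sets out from 11 (with 12) and comes back at 17. FeCl3·6H2O-catalysed intermolecular Michael addition of 12 to C6 of 11, anti to the C5 formyl group, gives methyl 2-(2-acetyl-3,4-diformyl-3-methylcyclobutyl)-2-methyl-3-oxobutanoate F1. Pyrrolidinium acetate then closes ring A at a different bond, by aldol addition of the C2 methyl ketone to the C3 aldehyde, and ring B by aldol condensation, giving 17.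

Step 8 (chemoselective dianion aldol). The step relies on the in situ enolate protection of the enolisable formyl/enone unit. The fallback sets out from 10 and comes back at 15, using a protecting group instead. t-BuMe2SiCl (1 equiv) and imidazole at −20 °C silylate the least hindered primary alcohol to give the C10 mono-silyl ether of the triol F2. Swern oxidation gives the silyloxymethyl keto-aldehyde F3. Dianion 14 adds to its only aldehyde at −78 °C to give the silylated aldol adduct F4. HF·pyridine gives the hydroxymethyl aldol adduct F5, and TEMPO/PhI(OAc)2 oxidises its primary alcohol selectively to return 15.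

Step 14 (double angeloylation). Both alcohols are secondary and flanked by quaternary carbons, and forcing conditions risk angelate-to-tiglate isomerisation. The fallback sets out from 23 and comes back at 26 by building the (Z)-alkene on the scaffold. Esterification with 2-[bis(2,2,2-trifluoroethoxy)phosphoryl]propanoic acid (N,N'-diisopropylcarbodiimide, DMAP) gives the bis(phosphonopropanoate) F6. Still–Gennari olefination with acetaldehyde (KN(SiMe3)2, 18-crown-6, THF, −78 °C) then gives 26.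

**Further compounds**
F1 | step 9 | methyl 2-(2-acetyl-3,4-diformyl-3-methylcyclobutyl)-2-methyl-3-oxobutanoate (labels 4R,5S,6S,7R,11R) | O=C[C@]1(C)[C@@H](C=O)[C@@H]([C@H]1C(C)=O)[C@](C)(C(C)=O)C(=O)OC
F2 | step 8 | [(1R,4R)-4-{[tert-butyl(dimethyl)silyl]oxymethyl}-2-(1-hydroxyethyl)-1-methylcyclobut-2-en-1-yl]methanol | OC[C@]1(C)[C@H](CO[Si](C)(C)C(C)(C)C)C=C1C(C)O
F3 | step 8 | (1R,4R)-2-acetyl-4-{[tert-butyl(dimethyl)silyl]oxymethyl}-1-methylcyclobut-2-ene-1-carbaldehyde | O=C[C@]1(C)[C@H](CO[Si](C)(C)C(C)(C)C)C=C1C(C)=O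
F4 | step 8 | methyl 5-[(1R,4R)-2-acetyl-4-{[tert-butyl(dimethyl)silyl]oxymethyl}-1-methylcyclobut-2-en-1-yl]-5-hydroxy-2-methyl-3-oxopentanoate | COC(=O)C(C)C(=O)CC(O)[C@]1(C)[C@H](CO[Si](C)(C)C(C)(C)C)C=C1C(C)=O
F5 | step 8 | methyl 5-[(1R,4R)-2-acetyl-4-(hydroxymethyl)-1-methylcyclobut-2-en-1-yl]-5-hydroxy-2-methyl-3-oxopentanoate | COC(=O)C(C)C(=O)CC(O)[C@]1(C)[C@H](CO)C=C1C(C)=O
F6 | step 14 | 4,6-bis{2-[bis(2,2,2-trifluoroethoxy)phosphoryl]propanoate} of 23 | CC(C(=O)O[C@@H]1C[C@@H](OC(=O)C(C)P(=O)(OCC(F)(F)F)OCC(F)(F)F)[C@]2(C)[C@@H]3[C@@H]([C@H]2C(=O)C[C@H]3C)[C@@]1(C)CO[Si](C)(C)C(C)(C)C)P(=O)(OCC(F)(F)F)OCC(F)(F)F
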